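## Retrosynthetic overview

1. The acid is freed last. Ring B (eight-membered) is opened at its CH2–CH2 bond (ring-closing metathesis, then hydrogenation) and at the carbinol–alkene bond (addition of the (Z)-alkenyllithium from ring A fragment 25 to the ring C ketone of trans-hydrindanone 17).
2. Ring A fragment 25 comes from (R)-citronellene by cross-metathesis, alkyne formation and a zirconocene-mediated enyne cyclisation/iodination that fixes the tetrasubstituted alkene geometry.
3. In 17 the butenyl side chain is added by iridium-catalysed allylation after a Stork–Danheiser transposition. Before that, ring D is built in one operation from monocyclic ring C precursor 8 and vinyltriphenylphosphonium bromide (Michael addition/intramolecular Wittig), then hydrogenated face-selectively.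
4. Enabling feature: ring C is carried as a cyclohexane-1,3-dione mono-enol ether, so the CO2H-bearing quaternary C/D fusion carbon is a β-keto ester α-carbon. The other fusion carbon holds an isobutyryl group whose C=O carbon becomes the isopropyl-bearing carbon of ring D. This nucleophile/electrophile pair takes up the two CH2 carbons of ring D.
5. Order of ring formation: C (Michael/Claisen), then D (key step); A separately; B last.

Key step: step 6

Remark: in 6–8 the β-keto ester carbon is configurationally labile and is drawn without configuration; the only fixed stereocentre there is the acyl-bearing carbon. Where a chiral catalyst or ligand is used, the antipode is the one that gives the stated descriptor.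

## Route

Step 1
Reactants: 1 methylglyoxal (2-oxopropanal, 40 wt% in water); 2 N-methoxy-N-methyl-2-(triphenylphosphoranylidene)acetamide
Product: 3 (E)-N-methoxy-N-methyl-4-oxopent-2-enamide
Conditions: CH2Cl2/H2O, 0 °C → rt
Reagents that add atoms: none
Why: Wittig olefination of the aldehyde carbonyl (far more electrophilic than the ketone) by the amide-stabilised ylide should give the (E)-enone amide, as stabilised ylides do.

Step 2
Reactants: 3 (E)-N-methoxy-N-methyl-4-oxopent-2-enamide; 4 dimethyl malonate
Product: 5 dimethyl 2-[(2R)-1-[methoxy(methyl)amino]-1,4-dioxopentan-2-yl]propanedioate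
Conditions: cinchona-derived bifunctional tertiary amine–squaramide organocatalyst (5 mol%, pseudoenantiomer that gives the (R)-adduct), toluene, −20 °C
Reagents that add atoms: none
Why: Organocatalytic asymmetric Michael addition in which the malonate should add to the carbon β to the ketone (the stronger acceptor group), i.e. α to the amide, with the catalyst face-selection setting the (R)-centre that becomes the C/D ring-fusion CH.

Step 3
Reactants: 5 dimethyl 2-[(2R)-1-[methoxy(methyl)amino]-1,4-dioxopentan-2-yl]propanedioate
Product: 6 methyl (6R)-6-[methoxy(methyl)carbamoyl]-2,4-dioxocyclohexane-1-carboxylate (enolised 1,3-dione)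
Conditions: NaOMe (1.1 equiv), MeOH, 0 °C → rt; then 1 M HCl to pH 3
Reagents that add atoms: none
Why: Intramolecular Claisen (Dieckmann-type) condensation of the methyl-ketone enolate on a malonate ester should close ring C as the six-membered 1,3-dione, driven by dione enolate formation, while the amide α-CH next to the anionic malonate carbon is not deprotonated.

Step 4
Reactants: 6 methyl (6R)-6-[methoxy(methyl)carbamoyl]-2,4-dioxocyclohexane-1-carboxylate
Product: 7 methyl (6R)-4-methoxy-6-[methoxy(methyl)carbamoyl]-2-oxocyclohex-3-ene-1-carboxylate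
Conditions: MeOH, TsOH·H2O (5 mol%), 3 Å molecular sieves, rt
Reagents that add atoms: methanol, CO
Why: Acid-catalysed enol etherification of the vinylogous acid should occur at the unhindered carbonyl remote from the ester, so the carbonyl next to the ester-bearing carbon stays free and that carbon remains a β-keto ester α-carbon.

Step 5
Reactants: 7 methyl (6R)-4-methoxy-6-[methoxy(methyl)carbamoyl]-2-oxocyclohex-3-ene-1-carboxylate
Product: 8 methyl (6R)-4-methoxy-6-(2-methylpropanoyl)-2-oxocyclohex-3-ene-1-carboxylate
Conditions: i-PrMgCl·LiCl (2.5 equiv), THF, −40 → 0 °C; sat. aq. NH4Cl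
Reagents that add atoms: isopropylmagnesium chloride, CC(C)[Mg]Cl
Why: Weinreb ketone synthesis in which the first equivalent of Grignard reagent deprotonates the β-keto ester (its magnesium enolate shields the ring carbonyl, the ester and the adjacent stereocentre) and the second adds once to the N-methoxy-N-methylamide, releasing the isopropyl ketone only on work-up.

Step 6
Reactants: 8 methyl (6R)-4-methoxy-6-(2-methylpropanoyl)-2-oxocyclohex-3-ene-1-carboxylate; 9 vinyltriphenylphosphonium bromide
Product: 11 methyl (3aR,7aS)-6-methoxy-4-oxo-1-(propan-2-yl)-3,4,7,7a-tetrahydro-3aH-indene-3a-carboxylate (trans-fused hydrindenone), via phosphorus ylide 10 (not isolated)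
Conditions: NaH (1.0 equiv), THF, 0 °C; then 9 (1.2 equiv), THF/DMF, 0 → 45 °C
Reagents that add atoms: none
Why: The sodium enolate of 8 adds through its β-keto ester carbon to the vinylphosphonium salt to give ylide 10, which closes ring D by intramolecular Wittig olefination of the isobutyryl ketone. The closest known reaction type is the vinyltriphenylphosphonium Michael/Wittig cyclopentene annulation of 2-(2-oxoalkyl) 1,3-dicarbonyl compounds. Ring D closes by five-membered (5-exo-trig) attack of the ylide carbon on the ketone carbonyl and loss of Ph3PO; every other carbonyl would need a four-membered ring. The only new stereocentre, the quaternary ring-fusion carbon, is set in the Michael step: the acyl group on the neighbouring carbon sits pseudo-axial to avoid allylic strain with the enolate ester, the electrophile enters anti to it, and the Wittig closure then gives the trans-hydrindene. The step needs C-alkylation at the doubly activated carbon and no epimerisation at the acyl-bearing CH; converting 8 fully into its stabilised enolate before the salt is added leaves no base able to enolise the ketone.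

Step 7
Reactants: 11 methyl (3aR,7aS)-6-methoxy-4-oxo-1-(propan-2-yl)-3,4,7,7a-tetrahydro-3aH-indene-3a-carboxylate
Product: 12 methyl (1R,3aR,7aS)-6-methoxy-4-oxo-1-(propan-2-yl)-1,2,3,4,7,7a-hexahydro-3aH-indene-3a-carboxylate
Conditions: H2 (1 atm), 10% Pd/C, EtOAc, rt
Reagents that add atoms: none
Why: Heterogeneous hydrogenation should add hydrogen to the trisubstituted cyclopentene from the face of the ring-fusion H, opposite the angular ester, placing the isopropyl group cis to the ester as in the target while the push–pull enol ether alkene stays intact.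

Step 8
Reactants: 12 methyl (1R,3aR,7aS)-6-methoxy-4-oxo-1-(propan-2-yl)-1,2,3,4,7,7a-hexahydro-3aH-indene-3a-carboxylate
Product: 14 methyl (1R,3aS,7aS)-6-oxo-1-(propan-2-yl)-1,2,3,6,7,7a-hexahydro-3aH-indene-3a-carboxylate, via allylic alcohol 13 (not isolated)
Conditions: NaBH4, CeCl3·7H2O, MeOH, −20 → 0 °C; then 2 M HCl, THF, rt
Reagents that add atoms: water, O
Why: Luche 1,2-reduction of the vinylogous ester carbonyl followed by acid hydrolysis with loss of water and methanol (Stork–Danheiser enone transposition) should remove the oxygen next to the quaternary carbon and unveil the ring C ketone at the future carbinol carbon.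

Step 9
Reactants: 14 methyl (1R,3aS,7aS)-6-oxo-1-(propan-2-yl)-1,2,3,6,7,7a-hexahydro-3aH-indene-3a-carboxylate
Product: 15 methyl (1R,3aS,7aS)-1-(propan-2-yl)-6-[(triethylsilyl)oxy]-1,2,3,4,7,7a-hexahydro-3aH-indene-3a-carboxylate
Conditions: Et3SiH (1.5 equiv), RhCl(PPh3)3 (2 mol%), toluene, 50 °C
Reagents that add atoms: triethylsilane, CC[SiH](CC)CC
Why: Rhodium-catalysed 1,4-hydrosilylation of the enone with a monohydrosilane should give the silyl enol ether regiospecifically towards the future side-chain carbon, which enolisation of the saturated ketone could not guarantee.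

Step 10
Reactants: 15 methyl (1R,3aS,7aS)-1-(propan-2-yl)-6-[(triethylsilyl)oxy]-1,2,3,4,7,7a-hexahydro-3aH-indene-3a-carboxylate; 16 (E)-but-2-en-1-yl methyl carbonate
Product: 17 methyl (1R,3aS,5R,7aS)-5-[(2S)-but-3-en-2-yl]-6-oxo-1-(propan-2-yl)octahydro-3aH-indene-3a-carboxylate
Conditions: [Ir(cod)Cl]2 (2 mol%), binaphthol-derived N,N-bis(1-phenylethyl)phosphoramidite (4 mol%, antipode that gives the (S)-allylic centre), CsF, ZnF2, DME, 50 °C; then DBU (cat.), CH2Cl2, rt
Reagents that add atoms: none
Why: Iridium-catalysed branched-selective asymmetric allylic alkylation of the fluoride-activated enol silane should set the methyl-bearing allylic stereocentre under ligand control, with the electrophile entering anti to the axial angular ester and base equilibration securing the equatorial side chain.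

Step 11
Reactants: 18 (R)-β-citronellene [(3R)-3,7-dimethylocta-1,6-diene]; 19 (Z)-1,4-bis(benzyloxy)but-2-ene
Product: 20 benzyl (2E,4R)-4,8-dimethylnona-2,7-dien-1-yl ether
Conditions: second-generation Grubbs catalyst RuCl2(H2IMes)(PCy3)(=CHPh) (3 mol%), 19 (2 equiv), CH2Cl2, 40 °C
Reagents that add atoms: none
Why: Cross-metathesis of the monosubstituted alkene of citronellene (the trisubstituted alkene is inert) with the symmetrical allylic ether should install the (E)-allylic benzyl ether without touching the stereocentre.

Step 12
Reactants: 20 benzyl (2E,4R)-4,8-dimethylnona-2,7-dien-1-yl ether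
Product: 21 (4R,5E)-7-(benzyloxy)-4-methylhept-5-enal
Conditions: O3, CH2Cl2/MeOH, pyridine, −78 °C (Sudan red 7B end-point); then Me2S, −78 °C → rt
Reagents that add atoms: ozone, [O-][O+]=O
Why: Ozonolysis should select the electron-rich trisubstituted alkene over the allylic-ether alkene, which is deactivated by the adjacent oxygen.

Step 13
Reactants: 21 (4R,5E)-7-(benzyloxy)-4-methylhept-5-enal
Product: 22 benzyl (2E,4R)-4-methyloct-2-en-7-yn-1-yl ether
Conditions: dimethyl (1-diazo-2-oxopropyl)phosphonate, K2CO3, MeOH, 0 °C → rt
Reagents that add atoms: dimethyl (1-diazo-2-oxopropyl)phosphonate, COP(=O)(OC)C(=[N+]=[N-])C(C)=O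
Why: Seyferth–Gilbert homologation with the Ohira–Bestmann reagent should convert the aldehyde into the terminal alkyne under mild base that leaves the remote stereocentre alone.

Step 14
Reactants: 22 benzyl (2E,4R)-4-methyloct-2-en-7-yn-1-yl ether
Product: 23 benzyl (2E,4R)-4-methylnon-2-en-7-yn-1-yl ether
Conditions: n-BuLi, THF, −78 °C; MeI, −78 °C → rt
Reagents that add atoms: iodomethane, CI
Why: Deprotonation of the terminal alkyne and C-methylation of the lithium acetylide.

Step 15
Reactants: 23 benzyl (2E,4R)-4-methylnon-2-en-7-yn-1-yl ether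
Product: 25 (2S,3R)-2-ethenyl-1-[(Z)-1-iodoethylidene]-3-methylcyclopentane, via alkenylzirconocene benzyloxide 24 (not isolated)
Conditions: Cp2ZrCl2, n-BuLi (2 equiv), THF, −78 °C; 23, −78 °C → rt; I2, 0 °C; aq. HCl
Reagents that add atoms: iodine, II
Why: Zirconocene-mediated reductive enyne cyclisation (Negishi type) should form ring A with methyl and the new substituent trans, β-alkoxide elimination of the benzyloxy group releasing the vinyl group, and iodine cleaving with retention the alkenyl–zirconium bond that syn-carbometalation places cis to the new ring bond.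

Step 16
Reactants: 25 (2S,3R)-2-ethenyl-1-[(Z)-1-iodoethylidene]-3-methylcyclopentane; 17 methyl (1R,3aS,5R,7aS)-5-[(2S)-but-3-en-2-yl]-6-oxo-1-(propan-2-yl)octahydro-3aH-indene-3a-carboxylate
Product: 27 tertiary alcohol: 17 with its ketone converted into C(OH) bearing the (Z)-1-[(2S,3R)-2-ethenyl-3-methylcyclopentylidene]ethyl group (alkenyl equatorial and OH axial), via alkenyllithium 26 (not isolated)
Conditions: 25 (1.5 equiv), t-BuLi (2 equiv per 25), Et2O, −78 °C; then 17, LaCl3·2LiCl, THF, −78 → −40 °C; H2O
Reagents that add atoms: none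
Why: Lithium–iodine exchange with retention of alkene geometry and 1,2-addition of the alkenyllithium (LaCl3·2LiCl suppresses enolisation) from the equatorial direction, trans to the neighbouring equatorial side chain, should give the axial tertiary alcohol of the target, the neopentyl methyl ester being too hindered to compete.

Step 17
Reactants: 27 tertiary alcohol (seco-diene)
Product: 28 methyl sesterfisherate with a (Z)-alkene in place of the ring B CH2–CH2 unit
Conditions: second-generation Grubbs catalyst RuCl2(H2IMes)(PCy3)(=CHPh) (10 mol%), toluene (2 mM), 80 °C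
Reagents that add atoms: none
Why: Ring-closing metathesis of the two monosubstituted alkenes, held close by the trans-diequatorial arrangement on ring C and the (Z)-tetrasubstituted alkene, should close ring B as its cis-cyclooctene while the tetrasubstituted alkene stays out.

Step 18
Reactants: 28 ring B dehydro methyl ester
Product: 29 methyl sesterfisherate
Conditions: H2 (1 atm), PtO2, EtOAc, rt
Reagents that add atoms: none
Why: Catalytic hydrogenation should saturate only the cis-disubstituted ring B alkene, the tetrasubstituted alkene being inert under these conditions.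

Step 19
Reactants: 29 methyl sesterfisherate
Product: 30 sesterfisheric acid
Conditions: NaSEt, DMF, 90 °C; then aq. HCl (pH 3)
Reagents that add atoms: none
Why: SN2 demethylation of the hindered angular methyl ester by thiolate at the methyl carbon should free the acid without acid or strong base acting on the tertiary allylic alcohol.

## Compound list

1 | methylglyoxal (2-oxopropanal) | CC(=O)C=O | starting material
2 | N-methoxy-N-methyl-2-(triphenylphosphoranylidene)acetamide | CON(C)C(=O)C=P(c1ccccc1)(c1ccccc1)c1ccccc1 | starting material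
3 | (E)-N-methoxy-N-methyl-4-oxopent-2-enamide | CC(=O)/C=C/C(=O)N(C)OC | intermediate
4 | dimethyl malonate | COC(=O)CC(=O)OC | starting material
5 | dimethyl 2-[(2R)-1-[methoxy(methyl)amino]-1,4-dioxopentan-2-yl]propanedioate | COC(=O)C(C(=O)OC)[C@H](C(=O)N(C)OC)CC(C)=O | intermediate
6 | methyl (6R)-6-[methoxy(methyl)carbamoyl]-2,4-dioxocyclohexane-1-carboxylate (enolised; diketo form drawn) | O=C1CC(=O)C(C(=O)OC)[C@H](C(=O)N(C)OC)C1 | intermediate
7 | methyl (6R)-4-methoxy-6-[methoxy(methyl)carbamoyl]-2-oxocyclohex-3-ene-1-carboxylate | COC1=CC(=O)C(C(=O)OC)[C@H](C(=O)N(C)OC)C1 | intermediate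
8 | methyl (6R)-4-methoxy-6-(2-methylpropanoyl)-2-oxocyclohex-3-ene-1-carboxylate | COC1=CC(=O)C(C(=O)OC)[C@H](C(=O)C(C)C)C1 | intermediate
9 | vinyltriphenylphosphonium bromide | C=C[P+](c1ccccc1)(c1ccccc1)c1ccccc1.[Br-] | starting material
10 | phosphorus ylide: methyl (1R,6R)-4-methoxy-6-(2-methylpropanoyl)-2-oxo-1-[2-(triphenylphosphoranylidene)ethyl]cyclohex-3-ene-1-carboxylate | COC1=CC(=O)[C@@](C(=O)OC)(CC=P(c2ccccc2)(c2ccccc2)c2ccccc2)[C@H](C(=O)C(C)C)C1 | intermediate
11 | methyl (3aR,7aS)-6-methoxy-4-oxo-1-(propan-2-yl)-3,4,7,7a-tetrahydro-3aH-indene-3a-carboxylate (trans-fused) | COC1=CC(=O)[C@@]2(C(=O)OC)CC=C(C(C)C)[C@@H]2C1 | intermediate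
12 | methyl (1R,3aR,7aS)-6-methoxy-4-oxo-1-(propan-2-yl)-1,2,3,4,7,7a-hexahydro-3aH-indene-3a-carboxylate | COC1=CC(=O)[C@@]2(C(=O)OC)CC[C@H](C(C)C)[C@@H]2C1 | intermediate
13 | methyl (1R,3aR,7aS)-4-hydroxy-6-methoxy-1-(propan-2-yl)-1,2,3,4,7,7a-hexahydro-3aH-indene-3a-carboxylate (carbinol configuration not specified) | COC1=CC(O)[C@@]2(C(=O)OC)CC[C@H](C(C)C)[C@@H]2C1 | intermediate
14 | methyl (1R,3aS,7aS)-6-oxo-1-(propan-2-yl)-1,2,3,6,7,7a-hexahydro-3aH-indene-3a-carboxylate | O=C1C=C[C@@]2(C(=O)OC)CC[C@H](C(C)C)[C@@H]2C1 | intermediate
15 | methyl (1R,3aS,7aS)-1-(propan-2-yl)-6-[(triethylsilyl)oxy]-1,2,3,4,7,7a-hexahydro-3aH-indene-3a-carboxylate | CC[Si](CC)(CC)OC1=CC[C@@]2(C(=O)OC)CC[C@H](C(C)C)[C@@H]2C1 | intermediate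
16 | (E)-but-2-en-1-yl methyl carbonate | C/C=C/COC(=O)OC | starting material
17 | methyl (1R,3aS,5R,7aS)-5-[(2S)-but-3-en-2-yl]-6-oxo-1-(propan-2-yl)octahydro-3aH-indene-3a-carboxylate | C=C[C@H](C)[C@H]1C[C@@]2(C(=O)OC)CC[C@H](C(C)C)[C@@H]2CC1=O | intermediate
18 | (R)-β-citronellene, (3R)-3,7-dimethylocta-1,6-diene | CC(C)=CCC[C@@H](C)C=C | starting material
19 | (Z)-1,4-bis(benzyloxy)but-2-ene | C(/C=C\COCc1ccccc1)OCc1ccccc1 | starting material
20 | benzyl (2E,4R)-4,8-dimethylnona-2,7-dien-1-yl ether | CC(C)=CCC[C@@H](C)/C=C/COCc1ccccc1 | intermediate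
21 | (4R,5E)-7-(benzyloxy)-4-methylhept-5-enal | O=CCC[C@@H](C)/C=C/COCc1ccccc1 | intermediate
22 | benzyl (2E,4R)-4-methyloct-2-en-7-yn-1-yl ether | C#CCC[C@@H](C)/C=C/COCc1ccccc1 | intermediate
23 | benzyl (2E,4R)-4-methylnon-2-en-7-yn-1-yl ether | CC#CCC[C@@H](C)/C=C/COCc1ccccc1 | intermediate
24 | alkenylzirconocene benzyloxide: (Z)-1-[(2S,3R)-2-ethenyl-3-methylcyclopentylidene]ethyl-zirconocene benzyloxide (Cp rings drawn σ-bonded) | C/C([Zr](OCc1ccccc1)(C1C=CC=C1)C1C=CC=C1)=C2\CC[C@@H](C)[C@@H]2C=C | intermediate
25 | (2S,3R)-2-ethenyl-1-[(Z)-1-iodoethylidene]-3-methylcyclopentane | C/C(I)=C1\CC[C@@H](C)[C@@H]1C=C | intermediate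
26 | (E)-1-[(2S,3R)-2-ethenyl-3-methylcyclopentylidene]ethyllithium | C/C([Li])=C1\CC[C@@H](C)[C@@H]1C=C | intermediate
27 | tertiary alcohol: 17 with the ketone replaced by C(OH) carrying the (Z)-1-[(2S,3R)-2-ethenyl-3-methylcyclopentylidene]ethyl group, OH axial | C=C[C@H](C)[C@H]2C[C@@]3(C(=O)OC)CC[C@H](C(C)C)[C@@H]3C[C@]2(O)/C(C)=C1/CC[C@@H](C)[C@@H]1C=C | intermediate
28 | methyl sesterfisherate with a (Z)-alkene in place of the ring B CH2–CH2 unit | C/C1=C2\CC[C@@H](C)[C@@H]2/C=C\[C@H](C)[C@H]2C[C@@]3(C(=O)OC)CC[C@H](C(C)C)[C@@H]3C[C@]12O | intermediate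
29 | methyl sesterfisherate | C/C1=C2\CC[C@@H](C)[C@@H]2CC[C@H](C)[C@H]2C[C@@]3(C(=O)OC)CC[C@H](C(C)C)[C@@H]3C[C@]12O | intermediate
30 | sesterfisheric acid | C/C1=C2\CC[C@@H](C)[C@@H]2CC[C@H](C)[C@H]2C[C@@]3(C(=O)O)CC[C@H](C(C)C)[C@@H]3C[C@]12O | target

## Step count and risks

Total step count: 19. Longest linear sequence: 14 steps (steps 1–10, then 16–19).

Steps most likely to fail:

Step 6. After the conjugate addition, the phosphorus ylide may be quenched by proton transfer from the carbon next to the isobutyryl ketone faster than it closes onto that hindered carbonyl. That would stall ring closure and erode the trans ring fusion by epimerisation. The fallback sets out from 8: its enolate is added to diphenyl(vinyl)sulfonium triflate (DBU, CH2Cl2, 0 °C) to give the sulfonium ylide F1. This ylide is much less basic, and it should add irreversibly to the ketone and close to the ring D epoxide F2 (a Corey–Chaykovsky epoxy-annulation that still forms both ring D bonds in one operation). Stereospecific deoxygenation of the epoxide F2 (PPh3, CH3ReO3 cat., benzene, 60 °C) comes back to the route at 11.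

Step 10. The aliphatic crotyl electrophile may give a poor branched-to-linear ratio or weak ligand control at the new allylic centre on this hindered enol silane. The fallback sets out from 15: desilylation and transmetalation (MeLi, THF, 0 °C; then CuI) give the copper enolate F3. This is allylated with enantiopure (S)-but-3-en-2-yl methyl carbonate under RhCl(PPh3)3/P(OMe)3 catalysis. That substitution is regiospecific for the branched position and stereospecific with net retention, so the side-chain stereocentre comes from the reagent instead of a catalyst. DBU equilibration then returns to the route at 17.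

Step 8. Hydride delivery to the deactivated, neopentyl vinylogous-ester carbonyl may be incomplete, and a stronger hydride would lose chemoselectivity against the methyl ester. The fallback sets out from 12 and reduces both carbonyls on purpose with LiAlH4 (THF, 0 °C) to the diol F4. Acid hydrolysis/transposition (1 M HCl, THF) gives the hydroxymethyl enone F5. Oxidation of the neopentyl alcohol (CrO3, H2SO4, acetone) gives the enone acid F6, and esterification with TMSCHN2 (MeOH/toluene) returns to the route at 14.

Further compounds

F1 | step 6 | sulfonium ylide: methyl (1R,6R)-1-[2-(diphenylsulfonio)ethan-2-id-1-yl]-4-methoxy-6-(2-methylpropanoyl)-2-oxocyclohex-3-ene-1-carboxylate | COC1=CC(=O)[C@@](C(=O)OC)(C[CH-][S+](c2ccccc2)c2ccccc2)[C@H](C(=O)C(C)C)C1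
F2 | step 6 | ring D epoxide of 11 (1,2-epoxide of the cyclopentene; epoxide configuration not specified) | COC1=CC(=O)[C@@]2(C(=O)OC)CC3OC3(C(C)C)[C@@H]2C1
F3 | step 10 | copper enolate corresponding to 15 | [Cu]OC1=CC[C@@]2(C(=O)OC)CC[C@H](C(C)C)[C@@H]2C1
F4 | step 8 | diol: 13 with the ester reduced to CH2OH | COC1=CC(O)[C@@]2(CO)CC[C@H](C(C)C)[C@@H]2C1
F5 | step 8 | hydroxymethyl enone: 14 with CH2OH in place of CO2Me | O=C1C=C[C@@]2(CO)CC[C@H](C(C)C)[C@@H]2C1
F6 | step 8 | enone acid: 14 with CO2H in place of CO2Me | O=C1C=C[C@@]2(C(=O)O)CC[C@H](C(C)C)[C@@H]2C1
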